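- A clearing time of 198 s, read from the amber run, is the number we carry: [substrate] there fell to 62.7% by 120 s, faster as it dropped, and a rate inverse to [substrate] (substrate inhibition) makes [substrate]² fall on a straight line, so we define the clearing time as the time that line takes to reach zero, and it scales with the square of the charge.

| flask | substrate | enzyme | impurity | remark | time |
|---|---|---|---|---|---|
| violet | 2.6 mM | 0.30 µM | 0.23 µM | run made earlier |  |
| amber | 42 mM | 0.30 µM | 0.23 µM | run made earlier |  |
| alpha | 40 mM | 0.30 µM | 0.23 µM |  | 2.5 min |
| theta | 20 mM | 0.30 µM | 0.23 µM |  | 2.5 min |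
| zeta | 13 mM | 0.30 µM | 0.23 µM |  | 2.5 min |
| eta | 3.0 mM | 0.30 µM | 0.23 µM |  | 2.5 min |
| epsilon | 25 mM | 0.30 µM | 0.23 µM |  | 2.5 min |
| beta | 50 mM | 0.30 µM | 0.23 µM |  | 2.5 min |

| run | time / s | target / % | substrate / % |
|---|---|---|---|
| violet | 10.0 | 100.0 | 0.4 |
| violet | 20.0 | 98.4 | 0.2 |
| violet | 40.0 | 99.0 | 0 |
| violet | 60.0 | 100.1 | 0 |
| violet | 80.0 | 101.3 | 0.9 |
| violet | 120 | 98.4 | 0.5 |
| amber | 20.0 | 2.0 | 94.7 |
| amber | 40.0 | 5.9 | 89.8 |
| amber | 50.0 | 4.6 | 86.7 |
| amber | 80.0 | 5.5 | 78.9 |
| amber | 120 | 7.7 | 62.7 |

(scatter of a reading: 1 percentage point)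



- the flasks by amount of target, in percent of the substrate charged, highest first, at 2.5 min (alpha / theta / zeta / eta / epsilon / beta)
- the amount of target, in percent of the substrate charged of the flask you put first, at 2.5 min
- the amount of target, in percent of the substrate charged of the flask you put last, at 2.5 min

- We hold each flask's clearing time against 150 s: epsilon needs 70.1 s, alpha 179 s and beta 280 s, so we rank the flasks by falling target as the charge rises, with beta last.
- By this line alpha keeps 40.5% of its substrate and beta 68.2%, so the 31.8% reacted in beta is our first upper bound on its target.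
- We tighten that from amber, which showed 5.5% target at 21.1% reacted and 7.7% at 37.3%; since beta's estimated share lies between, and if beta turns its reacted share into target as amber did, those two readings bracket the low answer, each with a scatter of 1 percentage point.
- By the same line we estimate that eta clears in 1.01 s, so we bracket the top answer between violet's last reading of 98.4% at 120 s and the full charge.
- The forecast, noting that amber “speeds up as substrate falls”, gave eta > zeta > theta > epsilon > alpha > beta, with top 100% and low 6%, both inside our brackets.
- The flasks give eta > zeta > theta > epsilon > alpha > beta, with top 99.9% inside its bracket and low 4.86%, under the lower edge by 0.64 points, less than the scatter.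

    substrate + enzyme → target + enzyme, rate k1*[substrate]*[enzyme]/(1 + ([substrate]/Km1) + ([substrate]/Ksi1)^2) (0.0640 M, 1.10 mM, k = 4.70 × 10⁷ M⁻¹ s⁻¹)
    substrate + target → side product (k = 0.880 M⁻¹ s⁻¹)
    enzyme + impurity → spent catalyst (k = 1.50 × 10⁷ M⁻¹ s⁻¹)
    2 enzyme ⇌ resting dimer (K = 4.40 × 10⁶ M⁻¹, k = 2.00 × 10⁶ M⁻¹ s⁻¹)

- The clearing-time line gave 68.2% of beta's substrate against 64% standing in that flask at 2.50 min, and 40.5% of alpha's against 40% in alpha at 2.50 min, although beta holds something that number doesn't show, a side product at 31.0%. Beta's target stays low mainly because of the crowding by [substrate] in the law that makes target: the run of beta without that crowding reaches 99.2% instead of 4.86%.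

The readings come from a simulation with made-up constants; noise was put on by code.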